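**Assumption:** 3‑phthalimidopropanal (2) and 4,5‑dibromo‑2‑(trichloroacetyl)pyrrole (9) are bought as catalogue compounds; R/S descriptors refer to the imidazole tautomers as written in the SMILES.

## Retrosynthetic overview

1. The last bonds made are the two amide C–N bonds: tetra‑amine 8 plus two equivalents of trichloroacetylpyrrole 9.
2. 8 comes from 7 (side‑chain amines as phthalimides, one imidazole as its N1‑ethoxycarbonyl derivative), which comes from carbamate 5 and aldehyde 2 by C5 hydroxyalkylation/dehydration on the one unacylated ring.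
3. Key step: 5 comes from the prochiral bis(2‑aminoimidazolyl)methane 4 by catalyst‑controlled N1–C(=O) bond formation on one of the two enantiotopic rings; this C–N bond fixes the configuration of the CH.
4. 4 comes from two 2‑aminoimidazoles (1) and aldehyde 2.
5. Ring order: no ring is constructed. The two 2‑aminoimidazoles enter intact in step 1 and the two dibromopyrroles intact in step 5.

## Route

Step 1
Reactants: 1 2‑aminoimidazole hemisulfate (3 equiv of the 2:1 salt); 2 3‑phthalimidopropanal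
Product: 4 2‑[3,3‑bis(2‑amino‑1H‑imidazol‑5‑yl)propyl]isoindoline‑1,3‑dione (achiral, prochiral CH), via 2‑[3‑(2‑amino‑1H‑imidazol‑5‑yl)‑3‑hydroxypropyl]isoindoline‑1,3‑dione 3 (not isolated)
Conditions: NaHCO3 (2 equiv per 1), THF–H2O 1:1, 40 °C; then AcOH to pH ≈ 4, 60 °C
Reagents that add atoms: none
Why: Free 2‑aminoimidazole is a carbon nucleophile at C4(5) and hydroxyalkylates with the aldehyde to give 3, which ionises in acid to a 2‑amino‑azafulvenium ion that a second 2‑aminoimidazole captures (double Friedel–Crafts, bis(heteroaryl)methane formation); excess 1 suppresses oligomers and no stereocentre is formed.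

Step 2
Reactants: 4 2‑[3,3‑bis(2‑amino‑1H‑imidazol‑5‑yl)propyl]isoindoline‑1,3‑dione
Product: 5 ethyl 2‑amino‑4‑[(1R)‑1‑(2‑amino‑1H‑imidazol‑5‑yl)‑3‑(1,3‑dioxoisoindolin‑2‑yl)propyl]‑1H‑imidazole‑1‑carboxylate
Conditions: (EtOCO)2O (1.0 equiv, syringe pump), peptide catalyst Boc‑Pmh‑Pro‑Aib‑Asp‑OMe (Pmh = π‑methylhistidine, 10 mol %; Pro opposite in configuration to Pmh and Asp, catalyst antipode chosen for (R)‑5), THF–DMF 9:1, −50 °C; used at once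
Reagents that add atoms: diethyl dicarbonate CCOC(=O)OC(=O)OCC
Why: Proposed new method: enantiotopic‑ring‑selective N‑ethoxycarbonylation of a prochiral bis(2‑aminoimidazolyl)methane – the catalyst's π‑methylimidazole is carbethoxylated by the dicarbonate to an acyl‑imidazolium, its Asp carboxylic acid docks one of the two rings as an amidinium–carboxylate salt bridge (switching off that ring), and the β‑turn delivers the acyl group to the distal ring nitrogen N1 of the other ring (the pro‑R ring with the correct catalyst antipode, found by screening), so the new C–N bond defines the (R)‑CH; further acylation of the minor mono‑carbamate to the bis‑carbamate upgrades ee; closest known reaction types are peptide‑catalysed remote desymmetrising acylation of diarylmethane bis‑phenols, chiral‑nucleophile alkoxycarbonyl transfer (Steglich type) and the classical N‑carbethoxylation of histidine imidazoles by diethyl dicarbonate.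

Step 3
Reactants: 5 ethyl 2‑amino‑4‑[(1R)‑1‑(2‑amino‑1H‑imidazol‑5‑yl)‑3‑(1,3‑dioxoisoindolin‑2‑yl)propyl]‑1H‑imidazole‑1‑carboxylate; 2 3‑phthalimidopropanal (1.5 equiv)
Product: 7 ethyl 2‑amino‑4‑[(1R)‑1‑{2‑amino‑4‑[(1E)‑3‑(1,3‑dioxoisoindolin‑2‑yl)prop‑1‑en‑1‑yl]‑1H‑imidazol‑5‑yl}‑3‑(1,3‑dioxoisoindolin‑2‑yl)propyl]‑1H‑imidazole‑1‑carboxylate, via ethyl 2‑amino‑4‑[(1R)‑1‑{2‑amino‑4‑[3‑(1,3‑dioxoisoindolin‑2‑yl)‑1‑hydroxypropyl]‑1H‑imidazol‑5‑yl}‑3‑(1,3‑dioxoisoindolin‑2‑yl)propyl]‑1H‑imidazole‑1‑carboxylate 6 (not isolated)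
Conditions: AcOH–MeCN 1:4, 4 Å MS, 45 °C
Reagents that add atoms: none
Why: Hydroxyalkylation occurs at the only electron‑rich free C–H (C5 of the unacylated ring) to give 6, which ionises to the azafulvenium ion and loses a β‑proton (E1) to the conjugated (E)‑alkene; the N1‑carbethoxy ring is too electron‑poor to react or to cyclise onto the cation, and the new C–C bond makes the two rings permanently different without touching the stereocentre.

Step 4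
Reactants: 7 ethyl 2‑amino‑4‑[(1R)‑1‑{2‑amino‑4‑[(1E)‑3‑(1,3‑dioxoisoindolin‑2‑yl)prop‑1‑en‑1‑yl]‑1H‑imidazol‑5‑yl}‑3‑(1,3‑dioxoisoindolin‑2‑yl)propyl]‑1H‑imidazole‑1‑carboxylate
Product: 8 5‑[(1S)‑3‑amino‑1‑(2‑amino‑1H‑imidazol‑5‑yl)propyl]‑4‑[(1E)‑3‑aminoprop‑1‑en‑1‑yl]‑1H‑imidazol‑2‑amine
Conditions: N2H4·H2O (10 equiv), EtOH, 50 °C, Ar; filter, isolate as free base
Reagents that add atoms: none
Why: Ing–Manske hydrazinolysis removes both phthalimides and the acyl‑azole‑type N1‑carbamate is transferred to hydrazine in the same pot; argon prevents diimide reduction of the alkene, and the descriptor changes to S only because the CIP priorities of the two rings swap.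

Step 5
Reactants: 8 5‑[(1S)‑3‑amino‑1‑(2‑amino‑1H‑imidazol‑5‑yl)propyl]‑4‑[(1E)‑3‑aminoprop‑1‑en‑1‑yl]‑1H‑imidazol‑2‑amine; 9 4,5‑dibromo‑2‑(trichloroacetyl)‑1H‑pyrrole (2.1 equiv)
Product: 10 N‑[(2E)‑3‑{2‑amino‑5‑[(1S)‑1‑(2‑amino‑1H‑imidazol‑5‑yl)‑3‑(4,5‑dibromo‑1H‑pyrrole‑2‑carboxamido)propyl]‑1H‑imidazol‑4‑yl}prop‑2‑en‑1‑yl]‑4,5‑dibromo‑1H‑pyrrole‑2‑carboxamide (target, CID 11411715)
Conditions: DMF, 23 °C
Reagents that add atoms: none
Why: Haloform‑type aminolysis of the trichloromethyl ketone acylates the two primary alkylamines chemoselectively (CHCl3 leaves), the usual way the pyrrole amides of oroidin‑type alkaloids are made; the weakly nucleophilic 2‑aminoimidazoles stay free.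

## Compound list

1 | 2‑aminoimidazole hemisulfate | Nc1ncc[nH]1.Nc1ncc[nH]1.OS(=O)(=O)O | starting material
2 | 3‑phthalimidopropanal | O=CCCN1C(=O)c2ccccc2C1=O | starting material
3 | 2‑[3‑(2‑amino‑1H‑imidazol‑5‑yl)‑3‑hydroxypropyl]isoindoline‑1,3‑dione (racemic) | Nc1ncc(C(O)CCN2C(=O)c3ccccc3C2=O)[nH]1 | intermediate
4 | 2‑[3,3‑bis(2‑amino‑1H‑imidazol‑5‑yl)propyl]isoindoline‑1,3‑dione | Nc1ncc(C(CCN2C(=O)c3ccccc3C2=O)c2cnc(N)[nH]2)[nH]1 | intermediate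
5 | ethyl 2‑amino‑4‑[(1R)‑1‑(2‑amino‑1H‑imidazol‑5‑yl)‑3‑(1,3‑dioxoisoindolin‑2‑yl)propyl]‑1H‑imidazole‑1‑carboxylate | CCOC(=O)n1cc(nc1N)[C@H](CCN1C(=O)c2ccccc2C1=O)c1cnc(N)[nH]1 | intermediate
6 | ethyl 2‑amino‑4‑[(1R)‑1‑{2‑amino‑4‑[3‑(1,3‑dioxoisoindolin‑2‑yl)‑1‑hydroxypropyl]‑1H‑imidazol‑5‑yl}‑3‑(1,3‑dioxoisoindolin‑2‑yl)propyl]‑1H‑imidazole‑1‑carboxylate (both carbinol epimers) | CCOC(=O)n1cc(nc1N)[C@H](CCN1C(=O)c2ccccc2C1=O)c1[nH]c(N)nc1C(O)CCN1C(=O)c2ccccc2C1=O | intermediate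
7 | ethyl 2‑amino‑4‑[(1R)‑1‑{2‑amino‑4‑[(1E)‑3‑(1,3‑dioxoisoindolin‑2‑yl)prop‑1‑en‑1‑yl]‑1H‑imidazol‑5‑yl}‑3‑(1,3‑dioxoisoindolin‑2‑yl)propyl]‑1H‑imidazole‑1‑carboxylate | CCOC(=O)n1cc(nc1N)[C@H](CCN1C(=O)c2ccccc2C1=O)c1[nH]c(N)nc1/C=C/CN1C(=O)c2ccccc2C1=O | intermediate
8 | 5‑[(1S)‑3‑amino‑1‑(2‑amino‑1H‑imidazol‑5‑yl)propyl]‑4‑[(1E)‑3‑aminoprop‑1‑en‑1‑yl]‑1H‑imidazol‑2‑amine | Nc1ncc([C@H](CCN)c2[nH]c(N)nc2/C=C/CN)[nH]1 | intermediate
9 | 4,5‑dibromo‑2‑(trichloroacetyl)‑1H‑pyrrole | O=C(c1cc(Br)c(Br)[nH]1)C(Cl)(Cl)Cl | starting material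
10 | N‑[(2E)‑3‑{2‑amino‑5‑[(1S)‑1‑(2‑amino‑1H‑imidazol‑5‑yl)‑3‑(4,5‑dibromo‑1H‑pyrrole‑2‑carboxamido)propyl]‑1H‑imidazol‑4‑yl}prop‑2‑en‑1‑yl]‑4,5‑dibromo‑1H‑pyrrole‑2‑carboxamide | Nc1ncc([C@H](CCNC(=O)c2cc(Br)c(Br)[nH]2)c2[nH]c(N)nc2/C=C/CNC(=O)c2cc(Br)c(Br)[nH]2)[nH]1 | target

## Step count and risks

Total step count: 5. Longest linear sequence: 5 steps (1 + 2 → 4 → 5 → 7 → 8 → 10).

**Step 2 (proposed new desymmetrisation).** Risks are uncatalysed background acylation, modest ee, and carbamate shuttling between the two rings, which would racemise 5. The fallback uses known chemistry, sets out from 4 and returns at 7. Treat 4 with diethyl dicarbonate (0.9 equiv, THF–DMF, 0 °C, no chiral catalyst – the classical imidazole N‑carbethoxylation) to give racemic ethyl 2‑amino‑4‑[1‑(2‑amino‑1H‑imidazol‑5‑yl)‑3‑(1,3‑dioxoisoindolin‑2‑yl)propyl]‑1H‑imidazole‑1‑carboxylate F1. Carry it through the step‑3 conditions to racemic ethyl 2‑amino‑4‑[1‑{2‑amino‑4‑[(1E)‑3‑(1,3‑dioxoisoindolin‑2‑yl)prop‑1‑en‑1‑yl]‑1H‑imidazol‑5‑yl}‑3‑(1,3‑dioxoisoindolin‑2‑yl)propyl]‑1H‑imidazole‑1‑carboxylate F2, where the stereocentre is configurationally fixed. Separate the enantiomers by preparative chiral SFC on a polysaccharide phase; the (R)‑enantiomer is 7 and the (S)‑enantiomer of that carbamate F3 is discarded.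

**Step 1 (double Friedel–Crafts).** Risks are oligomerisation, because the rings of 4 are still nucleophilic, and elimination to the vinylimidazole followed by its dimerisation. The fallback sets out from 2 and returns at 4. Condense 2 with imidazo[1,2‑a]pyrimidine (2.2 equiv, TFA cat., DCE, 60 °C), a masked 2‑aminoimidazole that is nucleophilic only at C3 and so cannot oligomerise, to give 2‑[3,3‑bis(imidazo[1,2‑a]pyrimidin‑3‑yl)propyl]isoindoline‑1,3‑dione F4. Hydrazinolysis (N2H4·H2O, EtOH, 80 °C) opens both pyrimidine rings and the phthalimide to give 3,3‑bis(2‑amino‑1H‑imidazol‑5‑yl)propan‑1‑amine F5. Selective re‑phthaloylation of its only aliphatic amine with N‑ethoxycarbonylphthalimide (aq NaHCO3) returns 4.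

**Step 3 (alkenylation of the hindered, half‑protected bis‑imidazole).** Risks are slow reaction at C5 next to the branched substituent, loss or N1→exocyclic‑N migration of the carbamate, and cyclisation of the cation onto the other ring. The fallback moves the alkene installation to the monomer and gives up the desymmetrisation; it sets out from 3 and returns at 8. Stop step 1 before acidification and isolate 3. Dehydrate one portion (AcOH, 60 °C) to 2‑[(2E)‑3‑(2‑amino‑1H‑imidazol‑5‑yl)prop‑2‑en‑1‑yl]isoindoline‑1,3‑dione F6. Ionise a second portion of 3 in AcOH in the presence of F6, whose ring C–H captures the azafulvenium ion, to give racemic 2‑[(2E)‑3‑{2‑amino‑5‑[1‑(2‑amino‑1H‑imidazol‑5‑yl)‑3‑(1,3‑dioxoisoindolin‑2‑yl)propyl]‑1H‑imidazol‑4‑yl}prop‑2‑en‑1‑yl]isoindoline‑1,3‑dione F7. Resolve by chiral SFC to the (1S)‑enantiomer of that bis‑phthalimide F8, discarding the (1R)‑enantiomer F9. Hydrazinolysis of F8 (N2H4·H2O, EtOH, Ar) gives 8.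

## Further compounds

F1 | step 2 | racemic ethyl 2‑amino‑4‑[1‑(2‑amino‑1H‑imidazol‑5‑yl)‑3‑(1,3‑dioxoisoindolin‑2‑yl)propyl]‑1H‑imidazole‑1‑carboxylate | CCOC(=O)n1cc(nc1N)C(CCN1C(=O)c2ccccc2C1=O)c1cnc(N)[nH]1
F2 | step 2 | racemic ethyl 2‑amino‑4‑[1‑{2‑amino‑4‑[(1E)‑3‑(1,3‑dioxoisoindolin‑2‑yl)prop‑1‑en‑1‑yl]‑1H‑imidazol‑5‑yl}‑3‑(1,3‑dioxoisoindolin‑2‑yl)propyl]‑1H‑imidazole‑1‑carboxylate | CCOC(=O)n1cc(nc1N)C(CCN1C(=O)c2ccccc2C1=O)c1[nH]c(N)nc1/C=C/CN1C(=O)c2ccccc2C1=O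
F3 | step 2 | ethyl 2‑amino‑4‑[(1S)‑1‑{2‑amino‑4‑[(1E)‑3‑(1,3‑dioxoisoindolin‑2‑yl)prop‑1‑en‑1‑yl]‑1H‑imidazol‑5‑yl}‑3‑(1,3‑dioxoisoindolin‑2‑yl)propyl]‑1H‑imidazole‑1‑carboxylate | CCOC(=O)n1cc(nc1N)[C@@H](CCN1C(=O)c2ccccc2C1=O)c1[nH]c(N)nc1/C=C/CN1C(=O)c2ccccc2C1=O
F4 | step 1 | 2‑[3,3‑bis(imidazo[1,2‑a]pyrimidin‑3‑yl)propyl]isoindoline‑1,3‑dione | O=C1c2ccccc2C(=O)N1CCC(c1cnc2ncccn12)c1cnc2ncccn12
F5 | step 1 | 3,3‑bis(2‑amino‑1H‑imidazol‑5‑yl)propan‑1‑amine | NCCC(c1cnc(N)[nH]1)c1cnc(N)[nH]1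
F6 | step 3 | 2‑[(2E)‑3‑(2‑amino‑1H‑imidazol‑5‑yl)prop‑2‑en‑1‑yl]isoindoline‑1,3‑dione | Nc1ncc(/C=C/CN2C(=O)c3ccccc3C2=O)[nH]1
F7 | step 3 | racemic 2‑[(2E)‑3‑{2‑amino‑5‑[1‑(2‑amino‑1H‑imidazol‑5‑yl)‑3‑(1,3‑dioxoisoindolin‑2‑yl)propyl]‑1H‑imidazol‑4‑yl}prop‑2‑en‑1‑yl]isoindoline‑1,3‑dione | Nc1ncc(C(CCN2C(=O)c3ccccc3C2=O)c2[nH]c(N)nc2/C=C/CN2C(=O)c3ccccc3C2=O)[nH]1
F8 | step 3 | 2‑[(2E)‑3‑{2‑amino‑5‑[(1S)‑1‑(2‑amino‑1H‑imidazol‑5‑yl)‑3‑(1,3‑dioxoisoindolin‑2‑yl)propyl]‑1H‑imidazol‑4‑yl}prop‑2‑en‑1‑yl]isoindoline‑1,3‑dione | Nc1ncc([C@H](CCN2C(=O)c3ccccc3C2=O)c2[nH]c(N)nc2/C=C/CN2C(=O)c3ccccc3C2=O)[nH]1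
F9 | step 3 | 2‑[(2E)‑3‑{2‑amino‑5‑[(1R)‑1‑(2‑amino‑1H‑imidazol‑5‑yl)‑3‑(1,3‑dioxoisoindolin‑2‑yl)propyl]‑1H‑imidazol‑4‑yl}prop‑2‑en‑1‑yl]isoindoline‑1,3‑dione | Nc1ncc([C@@H](CCN2C(=O)c3ccccc3C2=O)c2[nH]c(N)nc2/C=C/CN2C(=O)c3ccccc3C2=O)[nH]1
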